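**Retrosynthetic overview** (isochromene numbering C1–C8a for the core, C1'–C7' for the side chain)

1. Target 21 ← desilylation of 20 ← loss of HCl (C4a=C5) and MeOH (C1=C8a) from the bicyclic acetal 18, in which the carbocycle and the pyran are closed together by an intramolecular oxa-Diels–Alder reaction of enone/enol ether 17 (bonds O2–C1 and C4a–C8a).
2. 17 ← Michael union (C5–C4a) of dichloromethyl ketone 7 (C5–C8a and C1) with ethynyl ketone 16 (side chain plus C3, C4, C4a).
3. 16 ← light-driven acyl-radical ethynylation of enal 14 (C3–C4 bond) ← L-isoleucic acid 8 (C4', C5' bought; C3' by chelate-controlled MeMgBr addition; E-alkene by trans-hydroalumination).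
4. 7 ← dimethyl L-tartrate 1 (C8 bought; C7 by retentive dianion C-methylation; one ester → enol ether C8a=C1, the other → CHCl2 ketone C6/C5).
5. Ring order: both rings form in one cycloaddition; the two ring double bonds are installed last by elimination, and the extra chlorine on C5 is the leaving group that leaves the C5–Cl of the target.

Assumption: 1, 8, 10 and all named reagents are bought; the enol ether geometry in 6, 7 and 17 is left open because both isomers converge on 20.

**Route**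

Step 1
Reactants: 1 dimethyl (2R,3R)-2,3-dihydroxybutanedioate
Product: 2 dimethyl (2R,3R)-2-[(tert-butyldimethylsilyl)oxy]-3-hydroxybutanedioate
Conditions: TBSCl (1.05 equiv), imidazole, DMF, 0 °C
Reagents that add atoms: tert-butyldimethylsilyl chloride, CC(C)(C)[Si](C)(C)Cl
Why: Mono-O-silylation of a C2-symmetric diol can give only one mono-ether, and both stereocentres are those bought in tartaric acid.

Step 2
Reactants: 2 dimethyl (2R,3R)-2-[(tert-butyldimethylsilyl)oxy]-3-hydroxybutanedioate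
Product: 4 dimethyl (2R,3R)-2,3-bis[(tert-butyldimethylsilyl)oxy]-2-methylbutanedioate, via C-methylated lithium alkoxide 3 (not isolated)
Conditions: LiN(i-Pr)2 (2.3 equiv), THF–DMPU, −78 °C; MeI, −78 → −40 °C; then TBSOTf, −78 → 0 °C
Reagents that add atoms: iodomethane, CI; tert-butyldimethylsilyl trifluoromethanesulfonate, CC(C)(C)[Si](C)(C)OS(=O)(=O)C(F)(F)F
Why: Proposed new method: the lithium alkoxide/ester-enolate dianion sits in a six-membered lithium chelate, so MeI enters the enolate face anti to the ester on the carbinol carbon, replacing H by CH3 with retention and setting C7 (R) under control of the bought C8 centre (O→O silyl migration is degenerate here), after which the alkoxide is capped in the flask; the closest known reaction is the Fráter–Seebach alkylation of malate and other β-hydroxy ester dianions, not yet shown for an enolate carbon that carries a silyloxy group.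

Step 3
Reactants: 4 dimethyl (2R,3R)-2,3-bis[(tert-butyldimethylsilyl)oxy]-2-methylbutanedioate
Product: 6 methyl (2R,3S)-2,3-bis[(tert-butyldimethylsilyl)oxy]-5-methoxy-2-methylpent-4-enoate, via aldehyde 5 (not isolated)
Conditions: i-Bu2AlH (1.1 equiv), toluene, −78 °C; then Ph3P=CHOMe [MeOCH2PPh3Cl, KN(SiMe3)2, THF], −78 → 20 °C
Reagents that add atoms: (methoxymethyl)triphenylphosphonium chloride, COC[P+](c1ccccc1)(c1ccccc1)c1ccccc1.[Cl-]
Why: The ester on the tertiary carbon is much less hindered than the one on the quaternary carbon and is reduced to the aluminium hemiacetal, which is olefinated in the same flask (partial ester reduction, Wittig reaction) so the epimerisable α-silyloxy aldehyde is never isolated and C8 is untouched.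

Step 4
Reactants: 6 methyl (2R,3S)-2,3-bis[(tert-butyldimethylsilyl)oxy]-5-methoxy-2-methylpent-4-enoate
Product: 7 (3R,4S)-3,4-bis[(tert-butyldimethylsilyl)oxy]-1,1-dichloro-6-methoxy-3-methylhex-5-en-2-one
Conditions: CH2Cl2 (3 equiv), LiN(i-Pr)2 (2.5 equiv), THF, −78 °C; AcOH, −78 °C
Reagents that add atoms: dichloromethane, ClCCl
Why: Dichloromethyllithium made in the flask adds once to the ester because the tetrahedral lithium alkoxide survives at −78 °C (acyl substitution to an α,α-dichloromethyl ketone), and the enol ether is inert to it.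

Step 5
Reactants: 8 (2S,3S)-2-hydroxy-3-methylpentanoic acid
Product: 9 (2S,3S)-2-hydroxy-N-methoxy-N,3-dimethylpentanamide
Conditions: MeNH(OMe)·HCl, EDC·HCl, HOBt, N-methylmorpholine, CH2Cl2, 0 → 20 °C
Reagents that add atoms: N,O-dimethylhydroxylamine hydrochloride, CNOC.Cl
Why: Carbodiimide amide coupling gives the Weinreb amide without touching the two stereocentres bought in L-isoleucic acid.

Step 6
Reactants: 9 (2S,3S)-2-hydroxy-N-methoxy-N,3-dimethylpentanamide; 10 3,3-diethoxyprop-1-yne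
Product: 11 (5S,6S)-1,1-diethoxy-5-hydroxy-6-methyloct-2-yn-4-one
Conditions: n-BuLi (2.3 equiv), THF, −78 °C; then 9, −78 → 0 °C; AcOH
Reagents that add atoms: none
Why: The lithium acetylide of 10 adds once to the Weinreb amide through the stable chelated tetrahedral intermediate (Weinreb ketone synthesis), the first equivalent being spent on the free hydroxyl.

Step 7
Reactants: 11 (5S,6S)-1,1-diethoxy-5-hydroxy-6-methyloct-2-yn-4-one
Product: 12 (4R,5S,6S)-1,1-diethoxy-4,6-dimethyloct-2-yne-4,5-diol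
Conditions: MeMgBr (3 equiv), THF, −78 → −20 °C; aq NH4Cl
Reagents that add atoms: methylmagnesium bromide, C[Mg]Br
Why: The magnesium alkoxide of the α-hydroxy ketone forms a five-membered chelate and methyl adds to the carbonyl face anti to the sec-butyl group (Cram chelate-controlled Grignard addition), which sets C3' (R) under control of the bought C4' centre.

Step 8
Reactants: 12 (4R,5S,6S)-1,1-diethoxy-4,6-dimethyloct-2-yne-4,5-diol
Product: 14 (2E,4R,5S,6S)-4,5-dihydroxy-4,6-dimethyloct-2-enal, via allylic diol acetal 13 (not isolated)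
Conditions: NaAlH2(OCH2CH2OMe)2, THF, 0 → 20 °C; then 1 M HCl, THF, 0 °C
Reagents that add atoms: water, O
Why: The propargylic alkoxide delivers hydride intramolecularly to give the trans-alkenyl alane and hence the E-alkene (hydroxyl-directed trans-hydroalumination), and the acidic work-up hydrolyses the acetal to the enal as in the classical route to 4-hydroxy-2-enals.

Step 9
Reactants: 14 (2E,4R,5S,6S)-4,5-dihydroxy-4,6-dimethyloct-2-enal
Product: 15 (4E,6R,7S,8S)-6,7-dihydroxy-6,8-dimethyl-1-(trimethylsilyl)dec-4-en-1-yn-3-one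
Conditions: (n-Bu4N)4[W10O32] (2 mol %), TMS-EBX (1.5 equiv), MeCN, 390 nm LEDs, 20 °C, Ar
Reagents that add atoms: 1-[(trimethylsilyl)ethynyl]-1,2-benziodoxol-3(1H)-one, C[Si](C)(C)C#CI1OC(=O)c2ccccc12
Why: Proposed new method: photoexcited [W10O32]4− abstracts the formyl hydrogen atom of the enal, the α,β-unsaturated acyl radical adds to the iodine-bearing alkyne carbon of the trivalent-iodine reagent and β-fragmentation releases the ynone, so the C3–C4 bond of the future pyran is made by light in one step without an organometallic addition and a separate oxidation; the closest known reaction is the hydrogen-atom-transfer photocatalysed C–H alkynylation of saturated and aromatic aldehydes with alkynylbenziodoxolones or alkynyl sulfones, not yet shown for an enal or beside a free allylic diol.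

Step 10
Reactants: 7 (3R,4S)-3,4-bis[(tert-butyldimethylsilyl)oxy]-1,1-dichloro-6-methoxy-3-methylhex-5-en-2-one; 15 (4E,6R,7S,8S)-6,7-dihydroxy-6,8-dimethyl-1-(trimethylsilyl)dec-4-en-1-yn-3-one
Product: 17 (3S,4R,7E,10E,12R,13S,14S)-3,4-bis[(tert-butyldimethylsilyl)oxy]-6,6-dichloro-12,13-dihydroxy-1-methoxy-4,12,14-trimethylhexadeca-1,7,10-triene-5,9-dione, via terminal ynone 16 (not isolated)
Conditions: CsF (1.2 equiv), MeCN, 0 → 20 °C; AcOH
Reagents that add atoms: none
Why: Fluoride removes the alkynyl silyl group far faster than it attacks the silyl ethers, and the resulting base turns the acidic dichloromethyl ketone into its enolate, which adds to the terminal carbon of the ynone (Michael addition) and joins the two chiral fragments through the C5–C4a bond.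

Step 11
Reactants: 17 (3S,4R,7E,10E,12R,13S,14S)-3,4-bis[(tert-butyldimethylsilyl)oxy]-6,6-dichloro-12,13-dihydroxy-1-methoxy-4,12,14-trimethylhexadeca-1,7,10-triene-5,9-dione
Product: 20 (7R,8S)-7,8-bis[(tert-butyldimethylsilyl)oxy]-5-chloro-3-[(1E,3R,4S,5S)-3,4-dihydroxy-3,5-dimethylhept-1-en-1-yl]-7-methyl-7,8-dihydro-6H-isochromen-6-one, via cycloadduct 18 (not isolated), via chlorodienone acetal 19 (not isolated)
Conditions: toluene, 90 °C; then DBU (2.5 equiv), 20 → 60 °C
Reagents that add atoms: none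
Why: The enone (O2=C3–C4=C4a) and the tethered enol ether (C8a=C1) close both rings in an intramolecular inverse-electron-demand oxa-Diels–Alder reaction, helped by the two quaternary carbons in the tether, and DBU then removes HCl (E2, C4a–H/C5–Cl) and methanol (E1cB from C1) to give the conjugated chloro-azaphilone, the centres formed at C1, C4a and C8a being destroyed while C7 and C8 are untouched.

Step 12
Reactants: 20 (7R,8S)-7,8-bis[(tert-butyldimethylsilyl)oxy]-5-chloro-3-[(1E,3R,4S,5S)-3,4-dihydroxy-3,5-dimethylhept-1-en-1-yl]-7-methyl-7,8-dihydro-6H-isochromen-6-one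
Product: 21 (7R,8S)-5-chloro-3-[(1E,3R,4S,5S)-3,4-dihydroxy-3,5-dimethylhept-1-en-1-yl]-7,8-dihydroxy-7-methyl-7,8-dihydro-6H-isochromen-6-one
Conditions: HF·pyridine, pyridine, THF, 0 → 20 °C
Reagents that add atoms: none
Why: Buffered fluoride cleaves both silyl ethers (desilylation) without acid strong enough to ionise the tertiary allylic alcohol.

**Compound list**

1 | dimethyl (2R,3R)-2,3-dihydroxybutanedioate (dimethyl L-tartrate) | COC(=O)[C@H](O)[C@@H](O)C(=O)OC | starting material
2 | dimethyl (2R,3R)-2-[(tert-butyldimethylsilyl)oxy]-3-hydroxybutanedioate | COC(=O)[C@H](O[Si](C)(C)C(C)(C)C)[C@@H](O)C(=O)OC | intermediate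
3 | dimethyl (2R,3R)-2-[(tert-butyldimethylsilyl)oxy]-3-hydroxy-2-methylbutanedioate (formed as its lithium alkoxide) | COC(=O)[C@](C)(O[Si](C)(C)C(C)(C)C)[C@@H](O)C(=O)OC | intermediate
4 | dimethyl (2R,3R)-2,3-bis[(tert-butyldimethylsilyl)oxy]-2-methylbutanedioate | COC(=O)[C@](C)(O[Si](C)(C)C(C)(C)C)[C@@H](O[Si](C)(C)C(C)(C)C)C(=O)OC | intermediate
5 | methyl (2R,3R)-2,3-bis[(tert-butyldimethylsilyl)oxy]-2-methyl-4-oxobutanoate | COC(=O)[C@](C)(O[Si](C)(C)C(C)(C)C)[C@@H](O[Si](C)(C)C(C)(C)C)C=O | intermediate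
6 | methyl (2R,3S)-2,3-bis[(tert-butyldimethylsilyl)oxy]-5-methoxy-2-methylpent-4-enoate (E/Z mixture) | COC(=O)[C@](C)(O[Si](C)(C)C(C)(C)C)[C@@H](O[Si](C)(C)C(C)(C)C)C=COC | intermediate
7 | (3R,4S)-3,4-bis[(tert-butyldimethylsilyl)oxy]-1,1-dichloro-6-methoxy-3-methylhex-5-en-2-one (E/Z mixture) | ClC(Cl)C(=O)[C@](C)(O[Si](C)(C)C(C)(C)C)[C@@H](O[Si](C)(C)C(C)(C)C)C=COC | intermediate
8 | (2S,3S)-2-hydroxy-3-methylpentanoic acid (L-isoleucic acid) | CC[C@H](C)[C@H](O)C(O)=O | starting material
9 | (2S,3S)-2-hydroxy-N-methoxy-N,3-dimethylpentanamide | CC[C@H](C)[C@H](O)C(=O)N(C)OC | intermediate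
10 | 3,3-diethoxyprop-1-yne | CCOC(OCC)C#C | starting material
11 | (5S,6S)-1,1-diethoxy-5-hydroxy-6-methyloct-2-yn-4-one | CC[C@H](C)[C@H](O)C(=O)C#CC(OCC)OCC | intermediate
12 | (4R,5S,6S)-1,1-diethoxy-4,6-dimethyloct-2-yne-4,5-diol | CC[C@H](C)[C@H](O)[C@](C)(O)C#CC(OCC)OCC | intermediate
13 | (2E,4R,5S,6S)-1,1-diethoxy-4,6-dimethyloct-2-ene-4,5-diol | CC[C@H](C)[C@H](O)[C@](C)(O)/C=C/C(OCC)OCC | intermediate
14 | (2E,4R,5S,6S)-4,5-dihydroxy-4,6-dimethyloct-2-enal | CC[C@H](C)[C@H](O)[C@](C)(O)/C=C/C=O | intermediate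
15 | (4E,6R,7S,8S)-6,7-dihydroxy-6,8-dimethyl-1-(trimethylsilyl)dec-4-en-1-yn-3-one | CC[C@H](C)[C@H](O)[C@](C)(O)/C=C/C(=O)C#C[Si](C)(C)C | intermediate
16 | (4E,6R,7S,8S)-6,7-dihydroxy-6,8-dimethyldec-4-en-1-yn-3-one | CC[C@H](C)[C@H](O)[C@](C)(O)/C=C/C(=O)C#C | intermediate
17 | (3S,4R,7E,10E,12R,13S,14S)-3,4-bis[(tert-butyldimethylsilyl)oxy]-6,6-dichloro-12,13-dihydroxy-1-methoxy-4,12,14-trimethylhexadeca-1,7,10-triene-5,9-dione (enol ether E/Z mixture) | CC[C@H](C)[C@H](O)[C@](C)(O)/C=C/C(=O)/C=C/C(Cl)(Cl)C(=O)[C@](C)(O[Si](C)(C)C(C)(C)C)[C@@H](O[Si](C)(C)C(C)(C)C)C=COC | intermediate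
18 | (7R,8S)-7,8-bis[(tert-butyldimethylsilyl)oxy]-5,5-dichloro-3-[(1E,3R,4S,5S)-3,4-dihydroxy-3,5-dimethylhept-1-en-1-yl]-1-methoxy-7-methyl-4a,5,8,8a-tetrahydro-1H-isochromen-6(7H)-one (mixture at C1, C4a, C8a) | COC1OC(/C=C/[C@@](C)(O)[C@@H](O)[C@@H](C)CC)=CC2C1[C@H](O[Si](C)(C)C(C)(C)C)[C@@](C)(O[Si](C)(C)C(C)(C)C)C(=O)C2(Cl)Cl | intermediate
19 | (7R,8S)-7,8-bis[(tert-butyldimethylsilyl)oxy]-5-chloro-3-[(1E,3R,4S,5S)-3,4-dihydroxy-3,5-dimethylhept-1-en-1-yl]-1-methoxy-7-methyl-8,8a-dihydro-1H-isochromen-6(7H)-one (mixture at C1, C8a) | COC1OC(/C=C/[C@@](C)(O)[C@@H](O)[C@@H](C)CC)=CC2=C(Cl)C(=O)[C@](C)(O[Si](C)(C)C(C)(C)C)[C@@H](O[Si](C)(C)C(C)(C)C)C12 | intermediate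
20 | (7R,8S)-7,8-bis[(tert-butyldimethylsilyl)oxy]-5-chloro-3-[(1E,3R,4S,5S)-3,4-dihydroxy-3,5-dimethylhept-1-en-1-yl]-7-methyl-7,8-dihydro-6H-isochromen-6-one | CC[C@H](C)[C@H](O)[C@](C)(O)/C=C/C1=CC2=C(Cl)C(=O)[C@](C)(O[Si](C)(C)C(C)(C)C)[C@@H](O[Si](C)(C)C(C)(C)C)C2=CO1 | intermediate
21 | (7R,8S)-5-chloro-3-[(1E,3R,4S,5S)-3,4-dihydroxy-3,5-dimethylhept-1-en-1-yl]-7,8-dihydroxy-7-methyl-7,8-dihydro-6H-isochromen-6-one | CC[C@H](C)[C@H](O)[C@](C)(O)/C=C/C1=CC2=C(Cl)C(=O)[C@](C)(O)[C@@H](O)C2=CO1 | target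

**Totals**

Total step count: 12. Longest linear sequence: 8 steps (8 → 9 → 11 → 12 → 14 → 15 → 17 → 20 → 21; steps 5 to 12). The core branch (1 → 7, then steps 10 to 12) is 7 steps.

**Steps most likely to fail, each with a fallback**

Step 2 (retentive dianion C-methylation, proposed new; it sets C7). Fallback with known chemistry, from 2 back to 4: LiOH hydrolyses 2 to (2R,3R)-2-[(tert-butyldimethylsilyl)oxy]-3-hydroxybutanedioic acid F1. Its free α-hydroxy acid half is condensed with pivalaldehyde (TsOH, pentane, water separator) to the cis-dioxolanone (2R)-2-[(2R,4R)-2-tert-butyl-5-oxo-1,3-dioxolan-4-yl]-2-[(tert-butyldimethylsilyl)oxy]acetic acid F2. LiN(i-Pr)2 and MeI at −78 °C methylate the dioxolanone enolate anti to the tert-butyl group, that is with net retention (Seebach self-regeneration of stereocentres), giving (2R)-2-[(2R,4R)-2-tert-butyl-4-methyl-5-oxo-1,3-dioxolan-4-yl]-2-[(tert-butyldimethylsilyl)oxy]acetic acid F3. HCl in MeOH opens the acetal, esterifies and desilylates to dimethyl (2R,3R)-2,3-dihydroxy-2-methylbutanedioate F4, and TBSOTf with 2,6-lutidine silylates both hydroxyls to rejoin the route at 4.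

Step 9 (photochemical acyl-radical ethynylation, proposed new). The risks are hydrogen abstraction next to the free secondary hydroxyl and loss of the enal through radical addition. Fallback with known chemistry, from 14 back to 16: HC≡CMgBr (THF, −78 °C) adds to the enal to give (4E,6R,7S,8S)-6,8-dimethyldec-4-en-1-yne-3,6,7-triol F5 as a mixture at C3. MnO2 (CH2Cl2) oxidises only the doubly activated carbinol to the terminal ynone 16, which is isolated and used in step 10 with catalytic Cs2CO3 in place of CsF.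

Step 11 (cycloaddition and double elimination). The risks are a slow cycloaddition in the crowded tether and incomplete loss of methanol. Fallback from 17 back to 20: the enol ether is hydrolysed (pyridinium p-toluenesulfonate, acetone–water) to the aldehyde (3S,4R,7E,10E,12R,13S,14S)-3,4-bis[(tert-butyldimethylsilyl)oxy]-6,6-dichloro-12,13-dihydroxy-4,12,14-trimethyl-5,9-dioxohexadeca-7,10-dienal F6. Pyrrolidinium acetate (10 mol %, CH2Cl2) closes the carbocycle by an enamine-mediated intramolecular Michael addition of C8a to C4a, the C3 enol oxygen closes the lactol on C1, and DBU then removes water and HCl to give 20.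

Further compounds
F1 | step 2 | (2R,3R)-2-[(tert-butyldimethylsilyl)oxy]-3-hydroxybutanedioic acid | OC(=O)[C@H](O[Si](C)(C)C(C)(C)C)[C@@H](O)C(O)=O
F2 | step 2 | (2R)-2-[(2R,4R)-2-tert-butyl-5-oxo-1,3-dioxolan-4-yl]-2-[(tert-butyldimethylsilyl)oxy]acetic acid | OC(=O)[C@H](O[Si](C)(C)C(C)(C)C)[C@H]1O[C@@H](C(C)(C)C)OC1=O
F3 | step 2 | (2R)-2-[(2R,4R)-2-tert-butyl-4-methyl-5-oxo-1,3-dioxolan-4-yl]-2-[(tert-butyldimethylsilyl)oxy]acetic acid | OC(=O)[C@H](O[Si](C)(C)C(C)(C)C)[C@@]1(C)O[C@@H](C(C)(C)C)OC1=O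
F4 | step 2 | dimethyl (2R,3R)-2,3-dihydroxy-2-methylbutanedioate | COC(=O)[C@](C)(O)[C@@H](O)C(=O)OC
F5 | step 9 | (4E,6R,7S,8S)-6,8-dimethyldec-4-en-1-yne-3,6,7-triol (mixture at C3) | CC[C@H](C)[C@H](O)[C@](C)(O)/C=C/C(O)C#C
F6 | step 11 | (3S,4R,7E,10E,12R,13S,14S)-3,4-bis[(tert-butyldimethylsilyl)oxy]-6,6-dichloro-12,13-dihydroxy-4,12,14-trimethyl-5,9-dioxohexadeca-7,10-dienal | CC[C@H](C)[C@H](O)[C@](C)(O)/C=C/C(=O)/C=C/C(Cl)(Cl)C(=O)[C@](C)(O[Si](C)(C)C(C)(C)C)[C@@H](O[Si](C)(C)C(C)(C)C)CC=O
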